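## The problem

The target is a phenylcoumaran neolignan. It is a 2,3-dihydrobenzofuran (benzo ring A, dihydrofuran ring B) with a 4-hydroxy-3,5-dimethoxyphenyl group (ring C) on C2, a hydroxymethyl carbon (C9) on C3, a methoxy group on C7 and an (E)-3-hydroxyprop-1-enyl chain on C5. The only stereocentres are the adjacent C2 (R) and C3 (S), and their substituents are trans. Trans is the more stable arrangement on this ring, so C3 can be equilibrated into line with C2 while C9 is still a carbonyl carbon. The absolute configuration at C2 therefore has to come from a reagent, since nothing else in the molecule can induce it. Three features are fragile. The ring C phenol lies para to the benzylic C2–O1 bond and, as a phenoxide next to an acidic C3–H, can open ring B through a para-quinone methide. The cinnamyl alcohol ionises in acid and does not survive hydrogenolysis. Both aryl rings are easily oxidised. What makes the key step possible is that the C2–C3 bond of ring B is, one oxidation level higher, the furan C=C bond of a 7-methoxybenzofuran. C2 is its enol-ether carbon and C3 its benzylic carbon, and an aryl group on the first with a one-carbon unit on the second is exactly what a syn carbofunctionalisation of that bond leaves behind.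

## Retrosynthesis

**Target 14 to diester 13.** No skeletal bond is cut. The two primary alcohols are traced back to methyl esters and the phenol to its pivalate, so that one hydride reagent reveals all three hydroxyl groups in the last step. This is preferred to a benzyl ether (hydrogenolysis would saturate the side chain) or a silyl ether (one more step). It also keeps the phenol masked through every basic and palladium-mediated operation. The forward step asks for clean 1,2-reduction of the enoate and full cleavage of a hindered aryl pivalate.

**Diester 13 to aryl chloride 11 and methyl acrylate 12.** The C5–vinyl bond is cut. Carrying the acrylate through the key step would offer the aryl–palladium species a second alkene, and an aldehyde at C5 would deactivate the benzofuran. A chloride is inert to a palladium bisphosphine catalyst at moderate temperature but is opened by Pd/P(t-Bu)3. The precursor loses the three-carbon chain. The forward step is a Heck coupling of an electron-rich aryl chloride that must tolerate two esters.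

**Trans ester 11 to cis ester 10.** Only the configuration at C3 changes. A syn addition across the furan bond must give the cis product, and the ester at C9 makes C3–H acidic enough for equilibration to the trans isomer. The base must be non-nucleophilic so that the pivalate stays on. With the phenol masked, the quinone-methide pathway that could scramble C2 is closed.

**Cis ester 10 to benzofuran 5, aryl iodide 8 and carbon monoxide 9 (with methanol).** The C2–aryl and C3–C9 bonds are cut together. The neighbouring cuts are O1–C2, which needs a preformed stereodefined diarylpropane, and C2–C3 with O1–C2, which needs a fleeting quinone methide. The chosen cut instead uses two flat, stable aromatic partners, each two steps from commerce, and turns both furan carbons into the two stereocentres in one catalytic operation. The forward reaction must be regioselective (aryl to C2), syn, face-selective under ligand control, and must insert the alkene before CO.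

**Benzofuran 5 to acid 4, and 4 to salicylaldehyde 1 and ethyl bromoacetate 2 (through ester 3).** The furan C2–C3 bond is cut, and then O1–C2. This is the classical construction from an ortho-formylphenoxyacetic acid by Perkin-type cyclisation with loss of CO2. It avoids the separate high-temperature decarboxylation of a benzofuran-2-carboxylic acid. Both precursors are commercial.

**Aryl iodide 8 to bromide 7 and to 4-bromo-2,6-dimethoxyphenol 6.** The C–I bond is traced to C–Br and the pivalate to the phenol. Direct iodination of 2,6-dimethoxyphenol can go to C3 as well as C4, whereas 6 is commercial with the halogen already at C4. The iodide is wanted for silver-assisted ionisation and for discrimination from the C5–Cl bond of 5.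

## Roads not taken

**Alternative 1:** This plan cuts C3–C9 and the benzylic C2–O bond and takes them out with a formaldehyde unit as a temporary ring. A confined chiral Brønsted acid would add a formaldehyde oligomer across an internal alkene to give the trans-4,5-diaryl-1,3-dioxane A1 from the (E)-stilbene A2, and O1–C2 would be closed later.
- Merits: C3 is set directly with its final carbon substituent, so no epimerisation is needed. The acrylate arm is present from the start, so no late cross-coupling is needed. The better cation-stabilising ring C biases the regiochemistry correctly.
- Weak points: asymmetric Prins reactions of this kind are established for terminal styrenes, and a doubly aryl-substituted internal alkene is far less reactive. The electron-rich 4-aryl dioxane can re-ionise under the acid that forms it. After the key step the formal acetal must be opened under forcing acid beside an enoate, the acetate removed, ring B closed by displacement at C2, and the benzyl ether removed without hydrogenolysis.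
- Comparison: Alternative 1 is better in that it needs neither a base-mediated correction at C3 nor a race against CO. Against this, the chosen plan needs no throw-away ring, its key product already holds every skeletal atom of the ring system, and only three steps follow it. Both key steps lie beyond precedent.

**Alternative 2:** This plan cuts only O1–C2. Ag2O would oxidise the 4-alkyl-2,6-dimethoxyphenol of dihydrostilbene A4 to its para-quinone methide, and the ortho phenol of ring A would add to the exocyclic carbon to give the trans alcohol A3.
- Merits: quinone-methide trapping by a phenol is how phenylcoumarans form in lignification, so the key step is close to known biomimetic chemistry. No protecting groups are needed, and C3 relays its configuration to C2.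
- Weak points: the C3 stereocentre of A4 must be made beforehand by a separate asymmetric C–C bond formation, which makes the route several steps longer. The quinone methide has an acidic C3–H beside it and can tautomerise to a stilbene, destroying the only stereocentre. Ag2O must choose between two phenols. The later Heck coupling runs on an unprotected phenol and diol.
- Comparison: the key step of Alternative 2 is more secure than the chosen one, and this is conceded. The chosen plan offers in return convergence from two fragments of two steps each, absolute configuration created catalytically in the same step as the skeletal bonds, and a masked phenol throughout.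

**Alternative 3:** This plan cuts C2–C3 and O1–C2. The ortho-quinone methide A6, formed in situ, would combine with a benzylic sulfonium ylide built on a chiral sulfide in a [4+1] annulation to give the trans bis-silyl ether A5.
- Merits: both stereocentres and ring B arise in one step, trans directly. The reaction class is established, including asymmetric variants. The number of steps after the key step (Heck coupling, desilylation, reduction) is comparable to the chosen plan.
- Weak points: the established cases use aryl-substituted quinone methides and stabilised ylides. A6 carries an alkyl group with a β-silyloxy substituent and can isomerise to an ortho-hydroxystyrene or eliminate. The electron-rich, semi-stabilised ylide needs strong base and a stoichiometric chiral sulfide.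
- Comparison: Alternative 3 is better in forming the trans isomer directly and in resting on a known reaction class. The chosen plan offers bench-stable aromatic partners, catalytic chirality, and a C9 ester that lets C3 be corrected rather than controlled kinetically.

Key step: step 5

Assumption: the face selected by a given ligand antipode in an unprecedented insertion cannot be predicted with confidence, so the route is written with (R)-SEGPHOS, and its enantiomer would be used if the first assay of 10 shows the 2S series.

## Route

Step 1
Reactants: 1 5-chloro-2-hydroxy-3-methoxybenzaldehyde; 2 ethyl bromoacetate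
Product: 4 (4-chloro-2-formyl-6-methoxyphenoxy)acetic acid, via ethyl (4-chloro-2-formyl-6-methoxyphenoxy)acetate 3 (not isolated)
Conditions: K2CO3, DMF, rt; then 2 M aq. NaOH, 0 °C to rt; aq. HCl to pH 2
Reagents that add atoms: sodium hydroxide, SMILES [Na+].[OH-]
Why: Williamson etherification of the acidic salicylaldehyde phenoxide with an α-halo ester, then saponification, which is much faster than enolisation of the aryloxyacetate at room temperature, so the formyl group is left alone.

Step 2
Reactants: 4 (4-chloro-2-formyl-6-methoxyphenoxy)acetic acid
Product: 5 5-chloro-7-methoxybenzofuran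
Conditions: NaOAc, Ac2O, AcOH, 130 °C
Reagents that add atoms: none
Why: Intramolecular Perkin-type condensation of the mixed anhydride onto the ortho formyl group forms the furan C2–C3 bond, and decarboxylative loss of acetate aromatises the ring; this is the classical benzofuran synthesis from ortho-formylphenoxyacetic acids.

Step 3
Reactants: 6 4-bromo-2,6-dimethoxyphenol
Product: 7 4-bromo-2,6-dimethoxyphenyl 2,2-dimethylpropanoate (pivalate)
Conditions: PivCl, Et3N, DMAP (cat.), CH2Cl2, 0 °C to rt
Reagents that add atoms: pivaloyl chloride, SMILES CC(C)(C)C(=O)Cl
Why: DMAP-catalysed acylation of a hindered phenol; the pivalate resists methanol and amine bases in the later steps and falls to hydride at the end.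

Step 4
Reactants: 7 4-bromo-2,6-dimethoxyphenyl pivalate
Product: 8 4-iodo-2,6-dimethoxyphenyl pivalate
Conditions: NaI (2 equiv), CuI (5 mol%), trans-N,N'-dimethylcyclohexane-1,2-diamine (10 mol%), 1,4-dioxane, 110 °C
Reagents that add atoms: sodium iodide, SMILES [Na+].[I-]
Why: Copper-catalysed aromatic Finkelstein halogen exchange, driven by precipitation of NaBr; it tolerates esters and fixes the iodine at C4 without the regiochemical question of a direct iodination.

Step 5
Reactants: 5 5-chloro-7-methoxybenzofuran (3 equiv); 8 4-iodo-2,6-dimethoxyphenyl pivalate; 9 carbon monoxide
Product: 10 methyl (2R,3S)-5-chloro-2-[3,5-dimethoxy-4-(pivaloyloxy)phenyl]-7-methoxy-2,3-dihydrobenzofuran-3-carboxylate (cis)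
Conditions: Pd(OAc)2 (5 mol%), (R)-SEGPHOS [(R)-5,5'-bis(diphenylphosphino)-4,4'-bi-1,3-benzodioxole] (6 mol%), AgOTf (1.2 equiv), 2,6-di-tert-butyl-4-methylpyridine (1.5 equiv), MeOH (5 equiv), CO/N2 1:9 (1 atm), PhCF3, 60 °C
Reagents that add atoms: methanol, SMILES CO
Why: Proposed new method: Pd(OAc)2 is reduced in situ to zerovalent palladium, which adds oxidatively to the C–I bond of 8 (the C–Cl bond of 5 is inert here); AgOTf removes iodide, and the resulting cationic aryl–palladium bisphosphine complex binds the C2=C3 bond of 5 and inserts it syn, the aryl group going to the oxygen-bearing C2, as cationic palladium does with enol ethers, and the metal to benzylic C3, where it is held as an η3-benzyl. The single β-hydrogen, on C2, then lies on the face opposite to palladium, so syn β-hydride elimination is closed and the C3–Pd bond has time to take up CO with retention; methanol cleaves the acyl–palladium to the methyl ester and the hindered pyridine takes the proton, returning zerovalent palladium. The closest known reaction types are the intramolecular dearomative Heck/anion-capture cascades of tethered benzofurans and indoles, the three-component aryl-alkoxycarbonylation of norbornene, the alkoxycarbonylation of benzyl–palladium species and the asymmetric cationic Heck arylation of 2,3-dihydrofuran; an intermolecular enantioselective version on a benzofuran is not established. No ring is closed: the step forms the C2–aryl and C3–C9 bonds. C2 is set by the chiral bisphosphine, which must distinguish the two faces of the flat heteroarene in the insertion (aryl to the C2 Si face gives 2R); C3 follows from syn addition and retentive CO insertion and is therefore cis, which step 6 corrects. The step needs alkene insertion to precede CO insertion into the aryl–palladium bond, which the low CO partial pressure, the threefold excess of 5 and the limited methanol are meant to secure, and it needs the adduct not to rearomatise by loss of the C2 hydrogen, which the absence of stoichiometric carboxylate or carbonate base and the non-coordinating triflate are meant to secure.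

Step 6
Reactants: 10 cis ester
Product: 11 methyl (2R,3R)-5-chloro-2-[3,5-dimethoxy-4-(pivaloyloxy)phenyl]-7-methoxy-2,3-dihydrobenzofuran-3-carboxylate (trans)
Conditions: DBU (0.5 equiv), toluene, 60 °C
Reagents that add atoms: none
Why: Base-mediated epimerisation through the ester enolate moves the C3 ester to the less hindered face, trans to the C2 aryl group (the C3 descriptor changes from S to R); DBU is non-nucleophilic, so the pivalate stays. C2 is not touched, because β-elimination of O1 from the enolate would be the reverse of a disfavoured 5-endo-trig closure and the acylated phenol cannot form a para-quinone methide.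

Step 7
Reactants: 11 trans ester; 12 methyl acrylate (2 equiv)
Product: 13 methyl (2R,3R)-2-[3,5-dimethoxy-4-(pivaloyloxy)phenyl]-7-methoxy-5-[(E)-3-methoxy-3-oxoprop-1-en-1-yl]-2,3-dihydrobenzofuran-3-carboxylate
Conditions: Pd2(dba)3 (2.5 mol%), P(t-Bu)3 (10 mol%), Cy2NMe (1.5 equiv), 1,4-dioxane, 100 °C
Reagents that add atoms: none
Why: Mizoroki–Heck coupling of an aryl chloride; the bulky, electron-rich P(t-Bu)3 allows oxidative addition into the electron-rich C–Cl bond, syn insertion and syn β-hydride elimination give the (E)-cinnamate, and the tertiary amine base leaves both esters and the already thermodynamic C3 centre alone.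

Step 8
Reactants: 13 diester pivalate
Product: 14 4-[(2R,3S)-3-(hydroxymethyl)-5-[(E)-3-hydroxyprop-1-en-1-yl]-7-methoxy-2,3-dihydrobenzofuran-2-yl]-2,6-dimethoxyphenol (target)
Conditions: i-Bu2AlH (8 equiv), CH2Cl2, −78 to 0 °C; aq. potassium sodium tartrate
Reagents that add atoms: none
Why: Global hydride reduction: i-Bu2AlH reduces the enoate 1,2 to the allylic alcohol and the C3 ester to the hydroxymethyl group, and cleaves the aryl pivalate reductively, as in the established reduction of dehydrodiferulate-type diesters. The neutral tartrate work-up protects the cinnamyl alcohol. No stereocentre is touched; the C3 descriptor returns to S only because CH2OH ranks below C2.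

## Compound list

1 | 5-chloro-2-hydroxy-3-methoxybenzaldehyde | COc1cc(Cl)cc(C=O)c1O | starting material
2 | ethyl bromoacetate | CCOC(=O)CBr | starting material
3 | ethyl (4-chloro-2-formyl-6-methoxyphenoxy)acetate | CCOC(=O)COc1c(C=O)cc(Cl)cc1OC | intermediate (not isolated)
4 | (4-chloro-2-formyl-6-methoxyphenoxy)acetic acid | OC(=O)COc1c(C=O)cc(Cl)cc1OC | intermediate
5 | 5-chloro-7-methoxybenzofuran | COc1cc(Cl)cc2ccoc12 | intermediate
6 | 4-bromo-2,6-dimethoxyphenol | COc1cc(Br)cc(OC)c1O | starting material
7 | 4-bromo-2,6-dimethoxyphenyl pivalate | COc1cc(Br)cc(OC)c1OC(=O)C(C)(C)C | intermediate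
8 | 4-iodo-2,6-dimethoxyphenyl pivalate | COc1cc(I)cc(OC)c1OC(=O)C(C)(C)C | intermediate
9 | carbon monoxide | [C-]#[O+] | starting material
10 | methyl (2R,3S)-5-chloro-2-[3,5-dimethoxy-4-(pivaloyloxy)phenyl]-7-methoxy-2,3-dihydrobenzofuran-3-carboxylate (cis) | COc1cc([C@@H]2Oc3c(OC)cc(Cl)cc3[C@@H]2C(=O)OC)cc(OC)c1OC(=O)C(C)(C)C | intermediate
11 | methyl (2R,3R)-5-chloro-2-[3,5-dimethoxy-4-(pivaloyloxy)phenyl]-7-methoxy-2,3-dihydrobenzofuran-3-carboxylate (trans) | COc1cc([C@@H]2Oc3c(OC)cc(Cl)cc3[C@H]2C(=O)OC)cc(OC)c1OC(=O)C(C)(C)C | intermediate
12 | methyl acrylate | COC(=O)C=C | starting material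
13 | methyl (2R,3R)-2-[3,5-dimethoxy-4-(pivaloyloxy)phenyl]-7-methoxy-5-[(E)-3-methoxy-3-oxoprop-1-en-1-yl]-2,3-dihydrobenzofuran-3-carboxylate | COc1cc([C@@H]2Oc3c(OC)cc(/C=C/C(=O)OC)cc3[C@H]2C(=O)OC)cc(OC)c1OC(=O)C(C)(C)C | intermediate
14 | 4-[(2R,3S)-3-(hydroxymethyl)-5-[(E)-3-hydroxyprop-1-en-1-yl]-7-methoxy-2,3-dihydrobenzofuran-2-yl]-2,6-dimethoxyphenol | COc1cc([C@@H]2Oc3c(OC)cc(/C=C/CO)cc3[C@H]2CO)cc(OC)c1O | target

## Step count and risks

Total: 8 steps. Longest linear sequence: 6 steps (steps 1, 2, 5, 6, 7, 8 from 1; equally steps 3 to 8 from 6).

**Step 5 (key step).**
- What may go wrong: CO may insert into the aryl–palladium bond before the benzofuran does, which diverts 8 into direct methoxycarbonylation and acyl-Heck adducts. The benzylic palladium adduct may rearomatise by base-assisted loss of the C2 hydrogen, or be intercepted by a palladium hydride formed from methanol. Facial discrimination may be poor, because a flat, weakly binding heteroarene gives the ligand little to hold.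
- Fallback: this gives up the three-component union and forms C2–C3 by the known enantioselective intramolecular C–H insertion of an aryldiazoacetate into an ortho-benzyloxy group. It sets out from 5 and returns at 10.
  - Lithiation of 5 at C2 (n-BuLi, THF, −78 °C), B(OMe)3 and oxidation (H2O2, AcOH) give 5-chloro-7-methoxybenzofuran-2(3H)-one F1. Methanol with catalytic H2SO4 opens this to methyl (5-chloro-2-hydroxy-3-methoxyphenyl)acetate F2.
  - Separately, commercial syringaldehyde is pivaloylated (PivCl, Et3N) to 4-formyl-2,6-dimethoxyphenyl pivalate F3 and reduced (NaBH4, THF/MeOH, 0 °C) to 4-(hydroxymethyl)-2,6-dimethoxyphenyl pivalate F4.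
  - Mitsunobu etherification of F2 with F4 (PPh3, diisopropyl azodicarboxylate, THF) gives methyl (5-chloro-2-{[3,5-dimethoxy-4-(pivaloyloxy)phenyl]methoxy}-3-methoxyphenyl)acetate F5.
  - Diazo transfer (4-acetamidobenzenesulfonyl azide, DBU, MeCN) gives methyl 2-(5-chloro-2-{[3,5-dimethoxy-4-(pivaloyloxy)phenyl]methoxy}-3-methoxyphenyl)-2-diazoacetate F6.
  - Rh2(S-PTTL)4, or its enantiomer if that is the one that leads to the 2R,3S series, in toluene at low temperature should insert the carbene into the benzylic C–H bond and close ring B to the cis ester 10.

**Step 6.**
- What may go wrong: equilibration with an amidine base may be slow or incomplete. Prolonged heating could allow ring opening by β-elimination of O1 and reclosure, which would erode the enantiomeric purity at C2.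
- Fallback: this sets out from 10 and uses the classical alkoxide equilibration, accepting loss of the acyl group. NaOMe in MeOH at 0 °C should epimerise C3 and cleave the pivalate to give methyl (2R,3R)-5-chloro-2-(4-hydroxy-3,5-dimethoxyphenyl)-7-methoxy-2,3-dihydrobenzofuran-3-carboxylate F7, with the exposure kept short because the phenoxide is the species that can open ring B. Immediate re-acylation (PivCl, Et3N, DMAP, CH2Cl2) returns to 11.

**Step 7.**
- What may go wrong: oxidative addition into an aryl chloride that is para to an alkoxy oxygen may be sluggish. At the temperature needed, acrylate oligomerisation and slow base-mediated degradation at C3 would then compete.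
- Fallback: this sets out from 11 and forms the same C5–vinyl bond by transmetalation instead of carbopalladation. Suzuki–Miyaura coupling with commercial methyl (E)-3-(4,4,5,5-tetramethyl-1,3,2-dioxaborolan-2-yl)acrylate (Pd(OAc)2, SPhos, anhydrous K3PO4, toluene, 90 °C) returns directly to 13. No new compound is made on the way (entry F0).

**Step 2.**
- What may go wrong: the cyclised intermediate may dehydrate instead of decarboxylating, giving the benzofuran-2-carboxylic acid, which does not lose CO2 under these conditions. Tar formation at 130 °C is also possible.
- Fallback: this sets out from 1 (with 2) and accepts the carboxylate, removing it in a separate step. Heating with K2CO3 in DMF at 120 °C (alkylation, intramolecular aldol, dehydration) gives ethyl 5-chloro-7-methoxybenzofuran-2-carboxylate F8. Saponification (NaOH, EtOH/H2O) gives 5-chloro-7-methoxybenzofuran-2-carboxylic acid F9. Protodecarboxylation (Ag2CO3 cat., AcOH, DMSO, 120 °C) returns to 5.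

## Further compounds

F1 | step 5 | 5-chloro-7-methoxybenzofuran-2(3H)-one | COc1cc(Cl)cc2CC(=O)Oc12
F2 | step 5 | methyl (5-chloro-2-hydroxy-3-methoxyphenyl)acetate | COC(=O)Cc1cc(Cl)cc(OC)c1O
F3 | step 5 | 4-formyl-2,6-dimethoxyphenyl pivalate | COc1cc(C=O)cc(OC)c1OC(=O)C(C)(C)C
F4 | step 5 | 4-(hydroxymethyl)-2,6-dimethoxyphenyl pivalate | COc1cc(CO)cc(OC)c1OC(=O)C(C)(C)C
F5 | step 5 | methyl (5-chloro-2-{[3,5-dimethoxy-4-(pivaloyloxy)phenyl]methoxy}-3-methoxyphenyl)acetate | COC(=O)Cc1cc(Cl)cc(OC)c1OCc1cc(OC)c(OC(=O)C(C)(C)C)c(OC)c1
F6 | step 5 | methyl 2-(5-chloro-2-{[3,5-dimethoxy-4-(pivaloyloxy)phenyl]methoxy}-3-methoxyphenyl)-2-diazoacetate | COC(=O)C(=[N+]=[N-])c1cc(Cl)cc(OC)c1OCc1cc(OC)c(OC(=O)C(C)(C)C)c(OC)c1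
F7 | step 6 | methyl (2R,3R)-5-chloro-2-(4-hydroxy-3,5-dimethoxyphenyl)-7-methoxy-2,3-dihydrobenzofuran-3-carboxylate | COc1cc([C@@H]2Oc3c(OC)cc(Cl)cc3[C@H]2C(=O)OC)cc(OC)c1O
F0 | step 7 | none | none
F8 | step 2 | ethyl 5-chloro-7-methoxybenzofuran-2-carboxylate | CCOC(=O)c1cc2cc(Cl)cc(OC)c2o1
F9 | step 2 | 5-chloro-7-methoxybenzofuran-2-carboxylic acid | OC(=O)c1cc2cc(Cl)cc(OC)c2o1
A1 | alternative 1 | methyl (E)-3-{4-acetoxy-3-[(4S,5S)-4-(4-benzyloxy-3,5-dimethoxyphenyl)-1,3-dioxan-5-yl]-5-methoxyphenyl}acrylate | COc1cc([C@H]2OCOC[C@@H]2c3cc(/C=C/C(=O)OC)cc(OC)c3OC(C)=O)cc(OC)c1OCc1ccccc1
A2 | alternative 1 | methyl (E)-3-{4-acetoxy-3-[(E)-2-(4-benzyloxy-3,5-dimethoxyphenyl)ethenyl]-5-methoxyphenyl}acrylate | COc1cc(/C=C/c2cc(/C=C/C(=O)OC)cc(OC)c2OC(C)=O)cc(OC)c1OCc1ccccc1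
A3 | alternative 2 | [(2R,3S)-5-bromo-2-(4-hydroxy-3,5-dimethoxyphenyl)-7-methoxy-2,3-dihydrobenzofuran-3-yl]methanol | COc1cc([C@@H]2Oc3c(OC)cc(Br)cc3[C@H]2CO)cc(OC)c1O
A4 | alternative 2 | 4-bromo-2-[(2S)-1-hydroxy-3-(4-hydroxy-3,5-dimethoxyphenyl)propan-2-yl]-6-methoxyphenol | COc1cc(Br)cc([C@H](Cc2cc(OC)c(O)c(OC)c2)CO)c1O
A5 | alternative 3 | (2R,3S)-5-bromo-3-[(tert-butyldimethylsilyloxy)methyl]-2-[4-(tert-butyldimethylsilyloxy)-3,5-dimethoxyphenyl]-7-methoxy-2,3-dihydrobenzofuran | COc1cc([C@@H]2Oc3c(OC)cc(Br)cc3[C@H]2CO[Si](C)(C)C(C)(C)C)cc(OC)c1O[Si](C)(C)C(C)(C)C
A6 | alternative 3 | (6E)-4-bromo-6-[2-(tert-butyldimethylsilyloxy)ethylidene]-2-methoxycyclohexa-2,4-dien-1-one | O=C1C(OC)=CC(Br)=C/C1=C\CO[Si](C)(C)C(C)(C)C
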